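(The readings were generated by integration with constants of no real substance; noise was put on by code.)

- If I write the balance of initiator, the reagent charged in the smallest amount, each unit consumed ends in a chain begun, in spent initiator A, or as one of the pair in spent initiator B. I define the length N as monomer in chains over chains begun, so I want to know how chains begun grow with the loading.

| setting | autumn | spring | south-east | east |
|---|---|---|---|---|
| free monomer | 49 mM | 49 mM | 49 mM | 49 mM |
| transfer agent | 14.7 mM | 14.7 mM | 14.7 mM | 14.7 mM |
| initiator | 0.44 mol% | 0.83 mol% | 1 mol% | 0.5 mol% |
| remark | run made earlier | run made earlier |  |  |
| time |  |  | 30 min | 30 min |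

- autumn (time / min: monomer in chains / %, free monomer / %): 5.00: 45.4, 54.3; 10.0: 77.3, 23.2; 15.0: 89.4, 10.2; 20.0: 94.7, 4.5; 25.0: 97.0, 2.1; 30.0: 98.2, 1.5
- spring (time / min: monomer in chains / %, free monomer / %): 5.00: 63.7, 36.4; 10.0: 90.4, 9.4; 15.0: 97.0, 3.0; 20.0: 98.9, 0.7; 25.0: 99.5, 0; 30.0: 99.5, 0

(scatter of a reading: 0.3 percentage points)

- which of the two ends with the longer chains by the average number of monomer units in a chain (chains begun, living or dead) ("neither" if they lie within 10%) (south-east / east / neither)
- average number of monomer units in a chain (chains begun, living or dead) at the end, south-east
- average number of monomer units in a chain (chains begun, living or dead) at the end, east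

- the average divides the monomer in chains by the number of chains begun, living and dead together
- steps under discussion: free monomer + initiator -> living end + monomer in chains; free monomer + living end -> monomer in chains + living end; living end + transfer agent -> dead chain; initiator -> spent initiator A; 2 initiator -> spent initiator B
- the earlier runs do not show the number of chains; that part of a forecast is a guess

- The runs don't count chains, so I read a proxy. I take the log-slope s of free monomer, a pseudo-first-order slope, as proportional to the chains alive. Between 5.00 min and 15.0 min it reads 0.167 min⁻¹ in autumn and 0.250 min⁻¹ in spring.
- My carried quantity is the loading exponent n, the log of the slope ratio over the log of the loading ratio: 0.631, as a reading. I take chains begun to go as the loading to the power n.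
- Scaled by n from autumn, with south-east a step beyond the runs, I expect the east curve to fall with a log-slope of 0.181 min⁻¹ and halve every 3.83 min. I expect the south-east curve to fall with a log-slope of 0.281 min⁻¹ and halve every 2.47 min.
- At these slopes, free monomer at 30 min stands near 0.438% in east and 0.0218% in south-east, so monomer in chains levels near the charge in both.
- With equal monomer in chains, I reckon east longer by a factor of 1.55, which lies beyond the margin of 10%. I commit to that ratio, but the runs give me no absolute length.
- The forecast says east, with 170 for south-east and 285 for east, a ratio of 1.68, and adds: “Efficiency is inferred, so this is uncertain”.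
- The simulation gives east, with 332 for south-east and 513 for east. South-east at 30.0 min holds 0.148 mM of chains begun, living and dead, which is 30.1% of its initiator charge. Multiplying 332 by the factor from n gives 515 for east.

    free monomer + initiator → living end + monomer in chains (k = 0.0650 M⁻¹ s⁻¹)
    free monomer + living end → monomer in chains + living end, rate k2*[living end]*[free monomer] (k = 40.0 M⁻¹ s⁻¹)
    living end + transfer agent → dead chain (kL = 0.0280 M⁻¹ s⁻¹)
    initiator → spent initiator A (k = 0.00250 s⁻¹)
    2 initiator → spent initiator B (k = 5.00 M⁻¹ s⁻¹)

- In the flask like east but with 59 mM of transfer agent, the loading is east's, so n leaves chains begun unchanged and N follows monomer in chains: 461. That flask gives 447, with 89.0% of monomer in chains.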